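**Retrosynthetic overview**
- Stilbene: Mizoroki–Heck disconnection at the aryl–vinyl bond of the phenol ring (ring A) gives (S)-8-vinyl-5,7-dimethoxyflavan and 2-iodo-3,5-dimethoxy-4-methylphenol, with the phenol left free.
- Flavan: the O1–C8a bond and the C8–vinyl bond are made in one anionic operation from an open-chain (S)-benzylic alcohol (lithiation beside fluorine, aryne, alkoxide ring closure, C8 aryllithium, Negishi vinylation).
- Stereocentre: set before ring closure by tandem asymmetric transfer hydrogenation of a chalcone made from 2-fluoro-4,6-dimethoxybenzaldehyde and acetophenone; the C–O bond at that carbon is never broken afterwards.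
- Iodophenol: 2,6-dimethoxytoluene, C–H borylation/oxidation para to the methyl group, then ortho-iodination.
- Ring order: the three benzene rings are bought; the pyran ring is the only ring built, closed in step 4 after the stereocentre is in place and before the stilbene is made.

Assumption: the target is read as (2S) at the chroman carbon and E at the alkene; 1-fluoro-3,5-dimethoxybenzene, acetophenone, vinyl bromide (1 M in THF) and 2,6-dimethoxytoluene are taken as catalogue chemicals.

**Route**

Step 1
Reactants: 1 1-fluoro-3,5-dimethoxybenzene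
Product: 3 2-fluoro-4,6-dimethoxybenzaldehyde, via aryl iminium chloride 2 (not isolated)
Conditions: POCl3 (1.3 equiv), DMF, 0 to 70 °C; then H2O
Reagents that add atoms: N,N-dimethylformamide CN(C)C=O; water O
Why: Vilsmeier–Haack formylation, in which the chloroiminium electrophile attacks the position para to one methoxy group and ortho to the small fluorine rather than the position between two methoxy groups, and the iminium salt is hydrolysed on work-up.

Step 2
Reactants: 3 2-fluoro-4,6-dimethoxybenzaldehyde; 4 acetophenone
Product: 5 (E)-3-(2-fluoro-4,6-dimethoxyphenyl)-1-phenylprop-2-en-1-one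
Conditions: NaOH (aq, 0.5 equiv), EtOH, rt
Reagents that add atoms: none
Why: Claisen–Schmidt (crossed aldol) condensation of a non-enolisable aldehyde with acetophenone, with E1cB dehydration giving the E-enone.

Step 3
Reactants: 5 (E)-3-(2-fluoro-4,6-dimethoxyphenyl)-1-phenylprop-2-en-1-one
Product: 7 (1S)-3-(2-fluoro-4,6-dimethoxyphenyl)-1-phenylpropan-1-ol, via saturated ketone 6 (not isolated)
Conditions: RuCl[(S,S)-TsDPEN](p-cymene) (2 mol %), HCO2H/Et3N (5:2), DMF, 40 °C
Reagents that add atoms: none
Why: Noyori-type asymmetric transfer hydrogenation run as a tandem, in which the ruthenium hydride first reduces the enone C=C (1,4) and then the aryl alkyl ketone through the six-membered CH–π-controlled transition state of the (S,S) catalyst, giving the (S)-carbinol as it does with acetophenone.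

Step 4
Reactants: 7 (1S)-3-(2-fluoro-4,6-dimethoxyphenyl)-1-phenylpropan-1-ol; 8 vinyl bromide
Product: 14 (2S)-8-ethenyl-5,7-dimethoxy-2-phenylchroman, via lithium alkoxide 9 (not isolated), via ring-lithiated alkoxide 10 (not isolated), via aryne alkoxide 11 (not isolated), via 8-lithiochroman 12 (not isolated), via 8-chlorozinc chroman 13 (not isolated)
Conditions: s-BuLi (2.1 equiv), TMEDA, THF (0.03 M), −78 °C; warm to −20 °C; ZnCl2 (1.2 equiv), −20 °C to rt; then 8 (2 equiv), Pd(OAc)2 (3 mol %), SPhos (6 mol %), 45 °C
Reagents that add atoms: none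
Why: Proposed new method: s-BuLi makes the lithium alkoxide and then removes the ring proton flanked by F and OMe (directed ortho-metalation), warming expels LiF to give an aryne, the tethered alkoxide adds to the nearer aryne carbon (six-membered ring closure, also favoured electronically because the carbanion ends up ortho to OMe), and the resulting C8 aryllithium is transmetalated to zinc and vinylated (Negishi coupling), so ring closure and C8 functionalisation are regiodefined in one flask while the stereocentre, whose C–O bond is never broken, stays S; the closest known chemistry is the strong-base aryne ring closure of 3-(2-halophenyl)propan-1-ols to chromans and the fluoroarene lithiation–aryne cyclisation–electrophile trapping sequences used for benzo-fused heterocycles.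

Step 5
Reactants: 15 2,6-dimethoxytoluene
Product: 17 3,5-dimethoxy-4-methylphenol, via aryl pinacol boronate 16 (not isolated)
Conditions: [Ir(OMe)(cod)]2 (1.5 mol %), dtbpy (3 mol %), B2pin2 (0.6 equiv), THF, 80 °C; then KHSO5 (as 2KHSO5·KHSO4·K2SO4), acetone/H2O, rt
Reagents that add atoms: potassium peroxymonosulfate KHSO5 [K+].[O-]S(=O)(=O)OO
Why: Iridium-catalysed C–H borylation is sterically controlled and takes the only ring C–H with no ortho substituent (para to the methyl group), and oxidation of the C–B bond at that position gives the phenol (one-pot borylation–oxidation).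

Step 6
Reactants: 17 3,5-dimethoxy-4-methylphenol
Product: 18 2-iodo-3,5-dimethoxy-4-methylphenol
Conditions: N-iodosuccinimide (1.0 equiv), MeCN, 0 °C, dark
Reagents that add atoms: N-iodosuccinimide O=C1CCC(=O)N1I
Why: Electrophilic aromatic iodination of an electron-rich phenol whose para position is blocked by methyl and whose two ortho positions are equivalent, so one equivalent of reagent gives a single mono-iodide.

Step 7
Reactants: 14 (2S)-8-ethenyl-5,7-dimethoxy-2-phenylchroman; 18 2-iodo-3,5-dimethoxy-4-methylphenol
Product: 19 2-[(E)-2-[(2S)-5,7-dimethoxy-2-phenyl-3,4-dihydro-2H-chromen-8-yl]ethenyl]-3,5-dimethoxy-4-methylphenol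
Conditions: Pd2(dba)3 (2.5 mol %), P(t-Bu)3·HBF4 (10 mol %), Cy2NMe (2.2 equiv), 1,4-dioxane, 90 °C
Reagents that add atoms: none
Why: Mizoroki–Heck reaction, in which oxidative addition of the aryl iodide to zerovalent palladium, syn-carbopalladation at the unsubstituted alkene carbon and syn-β-hydride elimination give the E-stilbene, with the free phenol tolerated and the stereocentre untouched.

**Compound list**

1 | 1-fluoro-3,5-dimethoxybenzene | COc1cc(F)cc(OC)c1 | starting material
2 | N-[(2-fluoro-4,6-dimethoxyphenyl)methylidene]-N-methylmethanaminium chloride | COc1cc(F)c(C=[N+](C)C)c(OC)c1.[Cl-] | intermediate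
3 | 2-fluoro-4,6-dimethoxybenzaldehyde | COc1cc(F)c(C=O)c(OC)c1 | intermediate
4 | acetophenone | CC(=O)c1ccccc1 | starting material
5 | (E)-3-(2-fluoro-4,6-dimethoxyphenyl)-1-phenylprop-2-en-1-one | COc1cc(F)c(/C=C/C(=O)c2ccccc2)c(OC)c1 | intermediate
6 | 3-(2-fluoro-4,6-dimethoxyphenyl)-1-phenylpropan-1-one | COc1cc(F)c(CCC(=O)c2ccccc2)c(OC)c1 | intermediate
7 | (1S)-3-(2-fluoro-4,6-dimethoxyphenyl)-1-phenylpropan-1-ol | COc1cc(F)c(CC[C@H](O)c2ccccc2)c(OC)c1 | intermediate
8 | vinyl bromide (bromoethene) | C=CBr | starting material
9 | lithium (1S)-3-(2-fluoro-4,6-dimethoxyphenyl)-1-phenylpropan-1-olate | COc1cc(F)c(CC[C@H]([O-])c2ccccc2)c(OC)c1.[Li+] | intermediate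
10 | lithium (1S)-3-(2-fluoro-3-lithio-4,6-dimethoxyphenyl)-1-phenylpropan-1-olate | [Li]c1c(F)c(CC[C@H]([O-])c2ccccc2)c(OC)cc1OC.[Li+] | intermediate
11 | lithium (1S)-3-(2,3-didehydro-4,6-dimethoxyphenyl)-1-phenylpropan-1-olate (aryne) | COC1=CC(OC)=C(CC[C@H]([O-])c2ccccc2)C#C1.[Li+] | intermediate
12 | [(2S)-5,7-dimethoxy-2-phenyl-3,4-dihydro-2H-chromen-8-yl]lithium | [Li]c1c(OC)cc(OC)c2c1O[C@H](c1ccccc1)CC2 | intermediate
13 | chloro[(2S)-5,7-dimethoxy-2-phenyl-3,4-dihydro-2H-chromen-8-yl]zinc | Cl[Zn]c1c(OC)cc(OC)c2c1O[C@H](c1ccccc1)CC2 | intermediate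
14 | (2S)-8-ethenyl-5,7-dimethoxy-2-phenyl-3,4-dihydro-2H-chromene | C=Cc1c(OC)cc(OC)c2c1O[C@H](c1ccccc1)CC2 | intermediate
15 | 2,6-dimethoxytoluene (1,3-dimethoxy-2-methylbenzene) | COc1cccc(OC)c1C | starting material
16 | 2-(3,5-dimethoxy-4-methylphenyl)-4,4,5,5-tetramethyl-1,3,2-dioxaborolane | COc1cc(B2OC(C)(C)C(C)(C)O2)cc(OC)c1C | intermediate
17 | 3,5-dimethoxy-4-methylphenol | COc1cc(O)cc(OC)c1C | intermediate
18 | 2-iodo-3,5-dimethoxy-4-methylphenol | COc1cc(O)c(I)c(OC)c1C | intermediate
19 | 2-[(E)-2-[(2S)-5,7-dimethoxy-2-phenyl-3,4-dihydro-2H-chromen-8-yl]ethenyl]-3,5-dimethoxy-4-methylphenol (CNP0000264.1) | COc1cc(O)c(/C=C/c2c(OC)cc(OC)c3c2O[C@H](c2ccccc2)CC3)c(OC)c1C | target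

**Step count and risks**

Total steps: 7. Longest linear sequence: 5 (steps 1, 2, 3, 4, 7); the iodophenol branch is 2 steps (5, 6) and joins in step 7.

Most likely to fail, with fallbacks:

Step 4 (lithiation–aryne ring closure–Negishi). The risks are partial lithiation between the two methoxy groups instead of beside fluorine, intermolecular capture of the aryne, and loss of the C8 carbanion before transmetalation. The fallback sets out from 7 and gives up on keeping the carbanion. Lithium 2,2,6,6-tetramethylpiperidide (3 equiv, THF, −78 to 0 °C, then NH4Cl) lets the amine shuttle protons until lithiation beside fluorine leads to the aryne, the alkoxide closes the ring and the aryl anion is protonated, giving (2S)-5,7-dimethoxy-2-phenylchroman F1. N-Bromosuccinimide (1 equiv, CH2Cl2, −20 °C) then brominates C8, the position that 5,7-dialkoxyflavans halogenate first, giving (2S)-8-bromo-5,7-dimethoxy-2-phenylchroman F2. Suzuki–Miyaura coupling of F2 with potassium vinyltrifluoroborate (PdCl2(dppf), K2CO3, THF/H2O, 70 °C) comes back to the route at 14.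

Step 7 (Heck coupling of two electron-rich partners, each with two ortho substituents). The risks are slow insertion and some 1,1-diarylethene. The fallback sets out from 14 and fixes the alkene geometry on boron first. Cross-metathesis with vinylboronic acid pinacol ester (second-generation Grubbs catalyst, CH2Cl2, 40 °C) gives 2-[(E)-2-[(2S)-5,7-dimethoxy-2-phenyl-3,4-dihydro-2H-chromen-8-yl]ethenyl]-4,4,5,5-tetramethyl-1,3,2-dioxaborolane F3. Suzuki–Miyaura coupling of F3 with 18 (Pd(OAc)2, SPhos, K3PO4, THF/H2O, 50 °C) comes back to the route at 19.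

Step 3 (tandem C=C/C=O transfer hydrogenation). The risk is that the electron-rich enone is reduced slowly at carbon and stalls as allylic alcohol or ketone mixtures. The fallback sets out from 5 and separates the two reductions. Hydrogenation of only the C=C bond (H2, 1 atm, RhCl(PPh3)3, benzene/EtOH, rt) gives ketone 6, now isolated. Corey–Bakshi–Shibata reduction of 6 with (R)-2-methyl-CBS-oxazaborolidine (10 mol %) and BH3·SMe2 (THF, −20 °C) comes back to the route at 7. Every compound on this path is already in the list (entry F0).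

Further compounds
F1 | step 4 | (2S)-5,7-dimethoxy-2-phenyl-3,4-dihydro-2H-chromene | COc1cc(OC)c2c(c1)O[C@H](c1ccccc1)CC2
F2 | step 4 | (2S)-8-bromo-5,7-dimethoxy-2-phenyl-3,4-dihydro-2H-chromene | COc1cc(OC)c2c(c1Br)O[C@H](c1ccccc1)CC2
F3 | step 7 | 2-[(E)-2-[(2S)-5,7-dimethoxy-2-phenyl-3,4-dihydro-2H-chromen-8-yl]ethenyl]-4,4,5,5-tetramethyl-1,3,2-dioxaborolane | CC1(C)OB(/C=C/c2c(OC)cc(OC)c3c2O[C@H](c2ccccc2)CC3)OC1(C)C
F0 | step 3 | none | none
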